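All runs are simulated with constants of no real substance.

In a one-step world, with X + E -> L and E held steady, each minute takes the same fraction of the X present, whatever the charge; this is pseudo-first-order behaviour. X enters the candidate steps once, in exactly that step, and the held gas G feeds E, which starts with none dissolved. So I expect a short start-up and then a steady fractional loss.

the same everywhere: G 9.8 mM (held)

|  | X | remark | time |
|---|---|---|---|
| Friday's | 32 mM | run made earlier |  |
| Sunday's | 72 mM | run made earlier |  |
| oak | 48 mM |  | 5.0 min |
| cedar | 48 mM |  | 6.0 min |

| run | time / min | Q / % | J / % | L / % | X / % |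
|---|---|---|---|---|---|
| Friday's | 0.667 | 0 | 1 | 1 | 97 |
| Friday's | 2.00 | 4 | 0 | 7 | 92 |
| Friday's | 3.00 | 2 | 0 | 11 | 84 |
| Friday's | 5.00 | 7 | 0 | 12 | 74 |
| Sunday's | 1.33 | 0 | 0 | 5 | 94 |
| Sunday's | 2.50 | 4 | 1 | 7 | 87 |
| Sunday's | 4.00 | 5 | 0 | 12 | 83 |
| Sunday's | 5.00 | 5 | 3 | 13 | 78 |

(each reading ± 1.5 percentage points)

- for J the D are counted in
- as a solid, counted per litre of solution: D
- at the start none of E is dissolved
- the numbers in the tables scatter with a standard deviation of 1.5 percentage points
- candidate steps: X + E -> L; E + L -> J; E + L <-> Q; Q -> Z; D <-> J; G <-> E

* which of these there is most of at the end, counted by the X in it, oak (L / Q / J / X)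
* which of these there is most of at the end, counted by the X in it, cedar (L / Q / J / X)
* final amount of the leader among these, as a percentage of the X charged, in oak
* final amount of the leader among these, as a percentage of the X charged, in cedar

The readings fit this picture. Sunday's charge is 72 mM against Friday's 32 mM, a ratio of 2.25, yet at 5.00 min the X left is 74% on Friday and 78% on Sunday, a gap of 4 percentage points against a scatter of 1.5 points in each reading. So I treat the fraction left as nearly independent of the charge.

To skip the start-up, I reckon from each run's first reading to its last. The logarithm of the ratio of X, divided by the time between, gives 0.0625 /min for Friday's and 0.0508 /min for Sunday's. Their mean is my fractional loss rate, the fraction of the X present that goes per minute: 0.0567 /min.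

Oak's charge lies between the two, so I take the mean of the two last readings, 76.0%. Cedar runs 1.00 min longer, so the loss rate brings it to 71.8%. X stays far ahead of L, which reads 12% on Friday, so I name X as the leader in both flasks.

The forecast also names X in both, with 76% for oak and 72% for cedar, on the ground that “The fractional loss of X is nearly the same at both concentrations”.

The flasks give X as leader, at 75.7% in oak and 71.2% in cedar, both within the forecast's margin.

    X + E → L (k = 7.50 /M/min)
    E + L → J (k = 7.70 /M/min)
    E + L ⇌ Q (K = 62.0 /M, k = 230 /M/min)
    Q → Z (k = 0.0930 /min)
    D ⇌ J, rate k5*(cs5 - [J]) while solid is left; crystals form when [J] > cs5 (solubility = 0.590 mM, k = 7.00 /min)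
    G ⇌ E, rate k6*(csat - [E]) (kL = 2.10 /min)

In oak, E stands at 8.02 mM at 2.50 min and 8.14 mM at 5.00 min. Carrying oak's end value back to 2.0 min with the fractional loss rate of 0.0567 /min gives 89.7%, and oak stopped at that time holds 90.7% of its X.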